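**Plan**

Ring A is numbered C1 (methyl), C2 (arylethynyl arm), C3 (bears the quinone-methide carbon), C4 (ring B), C5 and C6 (both CH).
Retrosynthetic cuts, in order: the dienone of ring D and the two phenols go back to a tris(methyl ether) triarylcarbinol; then the carbinol C–phenyl bond; then ring A at C1–C6 and C4–C5, which removes the C5–C6 CH=CH unit and leaves a 2-pyrone; then the C2–C(sp) bond; last, the pyrone is split into a 1,3-diketone and a methylmalonyl unit.
Enabling feature: C5 and C6 of ring A carry only hydrogen, and ring B on C4 and ring D on the carbon attached to C3 are both 4-oxygenated phenyl rings. One symmetrical bis(4-methoxyphenyl) diketone can therefore deliver both, and C1–C4 with all four substituents map onto C3–C6 of a pyrone.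
Forward order: pyrone ring first (from commercial methylmalonic acid and the commercial diketone), then the alkyne arm by cross-coupling, then ring A by cycloaddition and double cycloreversion with commercial norbornadiene, then the phenyl ring, and finally ring D is unveiled as the cyclohexadienone.
Stereochemistry: the target has no stereogenic element; the carbinol centre made in step 6 is racemic and becomes planar again in step 7.

Key step: step 5

Remark: carbinols 13 and 14 are racemic. The transient adducts 10 and 11 are drawn as one enantiomer of the racemic exo adduct that is expected; their configuration is immaterial because every sp3 centre disappears in the same flask.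

**Route**

Step 1
Reactants: 1 methylmalonic acid
Product: 2 methylmalonyl dichloride
Conditions: SOCl2 (excess), 50 °C; distillation under reduced pressure
Reagents that add atoms: thionyl chloride, O=S(Cl)Cl
Why: Standard conversion of a carboxylic acid into its acid chloride through the chlorosulfite, with the volatile dichloride purified by distillation and used at once.

Step 2
Reactants: 2 methylmalonyl dichloride; 3 1,3-bis(4-methoxyphenyl)propane-1,3-dione
Product: 5 4-hydroxy-5-(4-methoxybenzoyl)-6-(4-methoxyphenyl)-3-methyl-2H-pyran-2-one, via C-acylated triketo acid chloride 4 (not isolated)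
Conditions: toluene, 100 °C, N2 sweep to carry off HCl
Reagents that add atoms: none
Why: Acylative cyclocondensation of a 1,3-diketone with a malonyl dichloride, the established route to 5-acyl-4-hydroxy-2-pyrones: the enolised diketone is C-acylated at its central carbon, the enol oxygen of one aroyl group then lactonises onto the second acid chloride, and the C3 methyl group blocks any further annulation.

Step 3
Reactants: 5 4-hydroxy-5-(4-methoxybenzoyl)-6-(4-methoxyphenyl)-3-methyl-2H-pyran-2-one
Product: 6 5-(4-methoxybenzoyl)-6-(4-methoxyphenyl)-3-methyl-2-oxo-2H-pyran-4-yl trifluoromethanesulfonate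
Conditions: Tf2O, Et3N, CH2Cl2, −78 to 0 °C
Reagents that add atoms: trifluoromethanesulfonic anhydride, O=S(=O)(OS(=O)(=O)C(F)(F)F)C(F)(F)F
Why: O-sulfonylation of the acidic 4-hydroxy group of a 4-hydroxy-2-pyrone (a vinylogous carboxylic acid) is routine, and with C3 blocked by methyl only the 4-triflate can form.

Step 4
Reactants: 6 5-(4-methoxybenzoyl)-6-(4-methoxyphenyl)-3-methyl-2-oxo-2H-pyran-4-yl trifluoromethanesulfonate; 7 4-ethynylanisole
Product: 8 5-(4-methoxybenzoyl)-6-(4-methoxyphenyl)-4-[(4-methoxyphenyl)ethynyl]-3-methyl-2H-pyran-2-one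
Conditions: Pd(PPh3)2Cl2 (5 mol %), CuI (10 mol %), iPr2NEt, degassed THF, 0 °C to rt
Reagents that add atoms: none
Why: Sonogashira coupling, well established for 4-sulfonyloxy- and 4-halo-2-pyrones: the vinylogous acyl triflate adds readily to zerovalent palladium formed in the flask, the copper acetylide transmetalates, and reductive elimination forms the C4–C(sp) bond, while the hindered amine cannot displace the triflate.

Step 5
Reactants: 8 5-(4-methoxybenzoyl)-6-(4-methoxyphenyl)-4-[(4-methoxyphenyl)ethynyl]-3-methyl-2H-pyran-2-one; 9 norbornadiene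
Product: 12 (4-methoxyphenyl)[6-(4-methoxyphenyl)-2-[(4-methoxyphenyl)ethynyl]-3-methylphenyl]methanone, via bridged lactone cycloadduct 10 (not isolated), via norbornene-fused cyclohexadiene 11 (not isolated)
Conditions: 9 (15 equiv), o-xylene, BHT (cat.), sealed tube, 170 °C
Reagents that add atoms: none
Why: One strained C=C of 9 should add suprafacially across pyrone C3 and C6 in an inverse-electron-demand [4+2] reaction (the 5-aroyl and 4-alkynyl groups lower the diene LUMO) to give lactone 10; retro-[4+2] loss of CO2 then gives diene 11, and a second retro-[4+2] expels cyclopentadiene. This is the known use of norbornadiene as an acetylene equivalent in Diels–Alder and retro-Diels–Alder benzannulation of 2-pyrones. Ring A closes by an intermolecular [4+2] cycloaddition that forms its C1–C6 and C4–C5 bonds (pyrone C3–CH and C6–CH) in one event, and the two cycloreversions make it aromatic with methyl, alkyne, aroyl and aryl already on C1–C4. No stereocentre survives, since all sp3 centres of 10 and 11 (exo addition expected) are lost on aromatisation. The step needs chemoselectivity for 9 over the pendant diarylalkyne and over a second pyrone adding to 11; the large excess of the strained alkene and the low dienophilicity of the hindered internal alkyne should secure it, and the symmetrical two-carbon partner leaves no regiochemical question. Because both diene termini are fully substituted, sealed-tube heating is planned.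

Step 6
Reactants: 12 (4-methoxyphenyl)[6-(4-methoxyphenyl)-2-[(4-methoxyphenyl)ethynyl]-3-methylphenyl]methanone
Product: 13 (4-methoxyphenyl)[6-(4-methoxyphenyl)-2-[(4-methoxyphenyl)ethynyl]-3-methylphenyl](phenyl)methanol (racemic)
Conditions: PhLi (2 equiv), THF, −78 to 0 °C; then H2O
Reagents that add atoms: phenyllithium, [Li]c1ccccc1
Why: 1,2-Addition of an aryllithium to a non-enolisable diaryl ketone is reliable even with two ortho substituents, the aryl ethers and the internal alkyne are inert to PhLi at low temperature, and the new carbinol centre is formed as a racemate that is planarised in the next step.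

Step 7
Reactants: 13 (4-methoxyphenyl)[6-(4-methoxyphenyl)-2-[(4-methoxyphenyl)ethynyl]-3-methylphenyl](phenyl)methanol
Product: 15 selaginellin A, via triphenol carbinol 14 (not isolated)
Conditions: BBr3 (excess), CH2Cl2, −78 °C to rt; then ice-water, aq NaHCO3
Reagents that add atoms: none
Why: BBr3 cleaves the three aryl methyl ethers (boron–oxygen complexation, then bromide attack at methyl), and on aqueous work-up the 4-hydroxyphenyl carbinol loses water through its trityl cation to the fuchsone-type quinone methide, the stable form of 4-hydroxytrityl alcohols; the alkyne cannot trap the cation because that would need an endocyclic vinyl cation in a five-membered ring.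

**Compound list**

1 | methylmalonic acid (2-methylpropanedioic acid) | CC(C(=O)O)C(=O)O | starting material
2 | methylmalonyl dichloride (2-methylpropanedioyl dichloride) | CC(C(=O)Cl)C(=O)Cl | intermediate
3 | 1,3-bis(4-methoxyphenyl)propane-1,3-dione | COc1ccc(C(=O)CC(=O)c2ccc(OC)cc2)cc1 | starting material
4 | 4,4-bis(4-methoxybenzoyl)-2-methyl-3-oxobutanoyl chloride (racemic, not isolated) | CC(C(=O)Cl)C(=O)C(C(=O)c1ccc(OC)cc1)C(=O)c1ccc(OC)cc1 | intermediate
5 | 4-hydroxy-5-(4-methoxybenzoyl)-6-(4-methoxyphenyl)-3-methyl-2H-pyran-2-one | Cc1c(O)c(C(=O)c2ccc(OC)cc2)c(-c2ccc(OC)cc2)oc1=O | intermediate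
6 | 5-(4-methoxybenzoyl)-6-(4-methoxyphenyl)-3-methyl-2-oxo-2H-pyran-4-yl trifluoromethanesulfonate | Cc1c(OS(=O)(=O)C(F)(F)F)c(C(=O)c2ccc(OC)cc2)c(-c2ccc(OC)cc2)oc1=O | intermediate
7 | 4-ethynylanisole (1-ethynyl-4-methoxybenzene) | C#Cc1ccc(OC)cc1 | starting material
8 | 5-(4-methoxybenzoyl)-6-(4-methoxyphenyl)-4-[(4-methoxyphenyl)ethynyl]-3-methyl-2H-pyran-2-one | Cc1c(C#Cc2ccc(OC)cc2)c(C(=O)c2ccc(OC)cc2)c(-c2ccc(OC)cc2)oc1=O | intermediate
9 | norbornadiene (bicyclo[2.2.1]hepta-2,5-diene) | C1=CC2C=CC1C2 | starting material
10 | [4+2] adduct of 8 and 9: 2-oxabicyclo[2.2.2]oct-5-en-3-one with 1-(4-methoxyphenyl), 4-methyl, 5-[(4-methoxyphenyl)ethynyl] and 6-(4-methoxybenzoyl) groups, fused across C7–C8 to the exo face of norborn-2-ene, norbornene skeleton on the lactone side (racemic, relative configuration drawn, not isolated) | C[C@]12C(=O)O[C@](c3ccc(OC)cc3)(C(C(=O)c3ccc(OC)cc3)=C1C#Cc1ccc(OC)cc1)[C@H]1[C@H]3C[C@H](C=C3)[C@@H]21 | intermediate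
11 | (4-methoxyphenyl)[5-(4-methoxyphenyl)-7-[(4-methoxyphenyl)ethynyl]-8-methyl-1,4,4a,8a-tetrahydro-1,4-methanonaphthalen-6-yl]methanone, cis-exo ring fusion (racemic, relative configuration drawn, not isolated) | CC1=C(C#Cc2ccc(OC)cc2)C(C(=O)c2ccc(OC)cc2)=C(c2ccc(OC)cc2)[C@H]2[C@H]3C[C@H](C=C3)[C@@H]12 | intermediate
12 | (4-methoxyphenyl)[6-(4-methoxyphenyl)-2-[(4-methoxyphenyl)ethynyl]-3-methylphenyl]methanone | Cc1ccc(-c2ccc(OC)cc2)c(C(=O)c2ccc(OC)cc2)c1C#Cc1ccc(OC)cc1 | intermediate
13 | (4-methoxyphenyl)[6-(4-methoxyphenyl)-2-[(4-methoxyphenyl)ethynyl]-3-methylphenyl](phenyl)methanol (racemic) | Cc1ccc(-c2ccc(OC)cc2)c(C(O)(c2ccc(OC)cc2)c2ccccc2)c1C#Cc1ccc(OC)cc1 | intermediate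
14 | (4-hydroxyphenyl)[6-(4-hydroxyphenyl)-2-[(4-hydroxyphenyl)ethynyl]-3-methylphenyl](phenyl)methanol (racemic, not isolated) | Cc1ccc(-c2ccc(O)cc2)c(C(O)(c2ccc(O)cc2)c2ccccc2)c1C#Cc1ccc(O)cc1 | intermediate
15 | selaginellin A, 4-[[6-(4-hydroxyphenyl)-2-[(4-hydroxyphenyl)ethynyl]-3-methylphenyl](phenyl)methylidene]cyclohexa-2,5-dien-1-one | Cc1ccc(-c2ccc(O)cc2)c(C(=C2C=CC(=O)C=C2)c2ccccc2)c1C#Cc1ccc(O)cc1 | target

**Count and risks**

Total step count: 7. Longest linear sequence: 7 steps (1 to 15); compounds 3, 7 and 9 enter along this single line.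

Steps most likely to fail:

1. Step 5. The cycloaddition may be too slow because both diene termini (pyrone C3 and C6) are fully substituted. Norbornadiene could then oligomerise, and the liberated cyclopentadiene or the pendant alkyne could begin to consume the pyrone before ring A has formed. The fallback sets out from 8 and replaces the strained alkene by a smaller, more electron-rich acetylene equivalent. Ethyl vinyl ether (neat, sealed tube, 130–150 °C) should add with its CH2 terminus at pyrone C6, and loss of CO2 should give [4-ethoxy-2-(4-methoxyphenyl)-6-[(4-methoxyphenyl)ethynyl]-5-methylcyclohexa-1,5-dien-1-yl](4-methoxyphenyl)methanone F1. The other regioisomer would converge as well. Warming F1 with TsOH in toluene at 80 °C should eliminate ethanol and return to the route at 12.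

2. Step 2. O-acylation of the enolised diketone, self-condensation of the acid chloride through its ketene, and HCl-promoted degradation may outrun the C-acylation and lactonisation sequence. The fallback sets out from 1 and 3 and uses an acid-free active ester in place of the dichloride. Acid 1 is esterified with 2,4,6-trichlorophenol (POCl3, 100 °C) to give bis(2,4,6-trichlorophenyl) 2-methylpropanedioate F2. Fusion of F2 with 3 (Ph2O, 200–220 °C) should release the acylating ketene slowly and close the pyrone with loss of two molecules of trichlorophenol, returning to the route at 5.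

3. Step 7. The tertiary carbinol may ionise under BBr3 well before the three ethers are cleaved. The trityl cation would then be exposed for hours to Lewis acid and bromide, so Friedel–Crafts closure onto ring B (fluorene formation) or addition of HBr across the alkyne may compete. The fallback sets out from 12 and moves the demethylation to the ketone stage, where no cation can form. BBr3 (CH2Cl2, −78 to 0 °C) should give (4-hydroxyphenyl)[6-(4-hydroxyphenyl)-2-[(4-hydroxyphenyl)ethynyl]-3-methylphenyl]methanone F3. Silylation (iPr3SiCl, imidazole, DMF) should give [6-[4-(triisopropylsilyloxy)phenyl]-2-[[4-(triisopropylsilyloxy)phenyl]ethynyl]-3-methylphenyl][4-(triisopropylsilyloxy)phenyl]methanone F4. PhLi (THF, −78 °C) should then give [6-[4-(triisopropylsilyloxy)phenyl]-2-[[4-(triisopropylsilyloxy)phenyl]ethynyl]-3-methylphenyl][4-(triisopropylsilyloxy)phenyl](phenyl)methanol F5. Bu4NF in THF at 0 °C followed by AcOH should remove the silyl groups and rejoin the route at 14, which dehydrates to 15 under the mild acid.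

**Further compounds**

F1 | step 5 | [4-ethoxy-2-(4-methoxyphenyl)-6-[(4-methoxyphenyl)ethynyl]-5-methylcyclohexa-1,5-dien-1-yl](4-methoxyphenyl)methanone (racemic) | CCOC1CC(c2ccc(OC)cc2)=C(C(=O)c2ccc(OC)cc2)C(C#Cc2ccc(OC)cc2)=C1C
F2 | step 2 | bis(2,4,6-trichlorophenyl) 2-methylpropanedioate | CC(C(=O)Oc1c(Cl)cc(Cl)cc1Cl)C(=O)Oc1c(Cl)cc(Cl)cc1Cl
F3 | step 7 | (4-hydroxyphenyl)[6-(4-hydroxyphenyl)-2-[(4-hydroxyphenyl)ethynyl]-3-methylphenyl]methanone | Cc1ccc(-c2ccc(O)cc2)c(C(=O)c2ccc(O)cc2)c1C#Cc1ccc(O)cc1
F4 | step 7 | [6-[4-(triisopropylsilyloxy)phenyl]-2-[[4-(triisopropylsilyloxy)phenyl]ethynyl]-3-methylphenyl][4-(triisopropylsilyloxy)phenyl]methanone | Cc1ccc(-c2ccc(O[Si](C(C)C)(C(C)C)C(C)C)cc2)c(C(=O)c2ccc(O[Si](C(C)C)(C(C)C)C(C)C)cc2)c1C#Cc1ccc(O[Si](C(C)C)(C(C)C)C(C)C)cc1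
F5 | step 7 | [6-[4-(triisopropylsilyloxy)phenyl]-2-[[4-(triisopropylsilyloxy)phenyl]ethynyl]-3-methylphenyl][4-(triisopropylsilyloxy)phenyl](phenyl)methanol (racemic) | Cc1ccc(-c2ccc(O[Si](C(C)C)(C(C)C)C(C)C)cc2)c(C(O)(c2ccc(O[Si](C(C)C)(C(C)C)C(C)C)cc2)c2ccccc2)c1C#Cc1ccc(O[Si](C(C)C)(C(C)C)C(C)C)cc1
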